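**Overview**

- The tetrahydrofuran ring of the target (O1, C2, C3, C4, C5) is locally meso: the methyl groups on C3 and C4 are cis, C2 and C5 carry the same aryl group, and each aryl group is trans to the methyl next to it. This mirror symmetry lets the C2–aryl and C5–aryl bonds be cut together, leaving a symmetric eight-carbon ring diacid (a carboxyl group in place of each aryl group) and two copies of one enantiopure aryl bromide.
- The aryl bromide is cut further at the aryl–carbinol carbon bond (aryl Grignard reagent plus Weinreb amide, then ketone reduction) and at the aryl ether C–O bond (Mitsunobu). This leads back to 4-bromo-2-methoxyphenol, methyl (R)-lactate and 4-bromo-1,2-dimethoxybenzene; the diacid goes back to a furan-2,5-diester and then to diethyl oxydiacetate and butane-2,3-dione.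
- Forward, the five-membered ring is closed first as an aromatic furan (Hinsberg condensation), then saturated and hydrolysed. The side chain is built on the bromoarene in five steps. Both aryl groups are attached to C2 and C5 last, in one twofold nickel/photoredox decarboxylative arylation, and fluoride then frees the two carbinols.
- Stereochemistry: C3/C4 cis comes from hydrogenation of the furan on one face. C2 and C5 are set in the key step, each aryl group entering anti to the adjacent methyl. The aryloxy carbon (S) comes from methyl (R)-lactate by Mitsunobu inversion, and the carbinol carbon (R) from chelation-controlled reduction of the ketone with Zn(BH4)2.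

Key step: step 10

Remark on the chemistry: two molecules of bromide 16 are consumed per molecule of diacid 7 in step 10, and the configuration of 7 at its carboxyl-bearing carbons is irrelevant because both carbons become planar radicals.

**Route**

Step 1
Reactants: 1 diethyl 2,2'-oxydiacetate; 2 butane-2,3-dione
Product: 4 3,4-dimethylfuran-2,5-dicarboxylic acid, via furan half ester 3 (not isolated)
Conditions: KOtBu (2.5 equiv), t-BuOH/THF, 0 °C to rt, 2 added slowly; then aq KOH, 70 °C; then HCl to pH 1
Reagents that add atoms: potassium hydroxide, [K+].[OH-] (oxygen of the carboxyl group freed by hydrolysis)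
Why: Hinsberg furan synthesis, in which the diglycolate enolate condenses twice with the 1,2-diketone in a Stobbe-like double aldol sequence (through a δ-lactone that opens to half ester 3), both dehydrations are driven by aromatisation, slow addition of the enolisable diketone limits its self-condensation, and aqueous KOH hydrolyses the remaining ester.

Step 2
Reactants: 4 3,4-dimethylfuran-2,5-dicarboxylic acid
Product: 5 dimethyl 3,4-dimethylfuran-2,5-dicarboxylate
Conditions: MeOH, H2SO4 (cat.), reflux
Reagents that add atoms: methanol, CO
Why: Fischer esterification of an aromatic diacid in excess methanol gives a neutral, easily purified diester that is a clean substrate for the hydrogenation.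

Step 3
Reactants: 5 dimethyl 3,4-dimethylfuran-2,5-dicarboxylate
Product: 6 dimethyl (2R,3S,4R,5S)-3,4-dimethyltetrahydrofuran-2,5-dicarboxylate (all-cis, meso)
Conditions: H2 (60 bar), Rh/Al2O3 (5 wt% Rh), MeOH, 50 °C
Reagents that add atoms: none
Why: Heterogeneous catalytic hydrogenation of a furan, in which the flat ring takes up all four hydrogens from the catalyst face so that the four substituents end up cis, which fixes the cis relation of the methyl groups on C3 and C4; rhodium on alumina saturates furans without hydrogenolysis of the ring C–O bonds, and the configuration at C2 and C5 is not needed later.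

Step 4
Reactants: 6 dimethyl (2R,3S,4R,5S)-3,4-dimethyltetrahydrofuran-2,5-dicarboxylate
Product: 7 (2R,3S,4R,5S)-3,4-dimethyltetrahydrofuran-2,5-dicarboxylic acid (all-cis, meso)
Conditions: LiOH·H2O (3 equiv), THF/H2O, rt; then HCl to pH 1
Reagents that add atoms: lithium hydroxide, [Li+].[OH-]
Why: Ester saponification with LiOH, in which any epimerisation next to the carboxylates is harmless because C2 and C5 lose their configuration in step 10, while the non-acidic C3 and C4 keep their cis relation.

Step 5
Reactants: 8 4-bromo-2-methoxyphenol; 9 methyl (R)-lactate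
Product: 10 methyl (S)-2-(4-bromo-2-methoxyphenoxy)propanoate
Conditions: PPh3, diisopropyl azodicarboxylate, THF, 0 °C to rt
Reagents that add atoms: none
Why: Mitsunobu etherification of a phenol with a secondary α-hydroxy ester proceeds by SN2 displacement of the oxyphosphonium group with inversion, which turns the (R) lactate carbon into the (S) aryloxy carbon and leaves the aryl bromide untouched.

Step 6
Reactants: 10 methyl (S)-2-(4-bromo-2-methoxyphenoxy)propanoate
Product: 11 (S)-2-(4-bromo-2-methoxyphenoxy)-N-methoxy-N-methylpropanamide
Conditions: MeNH(OMe)·HCl (1.5 equiv), iPrMgCl (3 equiv), THF, −20 °C; then aq NH4Cl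
Reagents that add atoms: N,O-dimethylhydroxylamine hydrochloride, CNOC.Cl
Why: Weinreb amide formation by aminolysis of the ester with the chloromagnesium amide made in the flask, which at −20 °C adds to the ester faster than the α-carbon is deprotonated or iPrMgCl exchanges with the electron-rich aryl bromide, so the (S) centre is retained.

Step 7
Reactants: 11 (S)-2-(4-bromo-2-methoxyphenoxy)-N-methoxy-N-methylpropanamide; 12 4-bromo-1,2-dimethoxybenzene
Product: 14 (S)-2-(4-bromo-2-methoxyphenoxy)-1-(3,4-dimethoxyphenyl)propan-1-one, via aryl Grignard reagent 13 (not isolated)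
Conditions: 12, Mg turnings, THF, 40 °C; then 11, THF, −20 to 0 °C; then cold 1 M HCl
Reagents that add atoms: none
Why: Weinreb ketone synthesis, in which the aryl Grignard reagent adds once to give a stable five-membered magnesium chelate that collapses to the ketone only on the cold acidic quench, so there is no over-addition, the enolisable (S) α-carbon never meets base as a ketone, and Br/Mg exchange with the aryl bromide of 11 is negligible at this temperature.

Step 8
Reactants: 14 (S)-2-(4-bromo-2-methoxyphenoxy)-1-(3,4-dimethoxyphenyl)propan-1-one
Product: 15 (1R,2S)-2-(4-bromo-2-methoxyphenoxy)-1-(3,4-dimethoxyphenyl)propan-1-ol (erythro)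
Conditions: Zn(BH4)2, Et2O/CH2Cl2, −20 to 0 °C; then aq NH4Cl
Reagents that add atoms: none
Why: Chelation-controlled (Cram chelate) hydride reduction, in which zinc bridges the carbonyl oxygen and the α-aryloxy oxygen (assisted by the neighbouring methoxy group) and hydride attacks the locked chelate from the side of the small α-hydrogen, giving the erythro alcohol with the new (R) carbinol centre anti to the (S) aryloxy carbon; the near-neutral reagent neither enolises the ketone nor touches the aryl bromide.

Step 9
Reactants: 15 (1R,2S)-2-(4-bromo-2-methoxyphenoxy)-1-(3,4-dimethoxyphenyl)propan-1-ol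
Product: 16 {[(1R,2S)-2-(4-bromo-2-methoxyphenoxy)-1-(3,4-dimethoxyphenyl)propyl]oxy}(tert-butyl)dimethylsilane
Conditions: t-BuMe2SiOTf, 2,6-lutidine, CH2Cl2, −20 to 0 °C
Reagents that add atoms: tert-butyldimethylsilyl trifluoromethanesulfonate, CC(C)(C)[Si](C)(C)OS(=O)(=O)C(F)(F)F
Why: Silylation of a hindered secondary benzylic alcohol with a silyl triflate and a hindered pyridine base proceeds without acid that could ionise the carbinol, and the silyl ether masks the oxidation-prone benzylic alcohol for the photoredox step and is removable with fluoride.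

Step 10
Reactants: 7 (2R,3S,4R,5S)-3,4-dimethyltetrahydrofuran-2,5-dicarboxylic acid; 16 {[(1R,2S)-2-(4-bromo-2-methoxyphenoxy)-1-(3,4-dimethoxyphenyl)propyl]oxy}(tert-butyl)dimethylsilane (two equivalents are incorporated)
Product: 19 bis(tert-butyldimethylsilyl) ether of the target, via monoaryl acid 17 (not isolated), via ring-diastereomeric monoaryl acid 18 (not isolated)
Conditions: 16 (2.4 equiv), Ir[dF(CF3)ppy]2(dtbbpy)PF6 (2 mol%), NiCl2(dme) (20 mol%), 4,4'-di-tert-butyl-2,2'-bipyridine (20 mol%), Cs2CO3 (4 equiv), degassed DMF, blue LEDs (450 nm), 25 °C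
Reagents that add atoms: none
Why: Twofold metallaphotoredox decarboxylative arylation: the photoexcited trivalent iridium complex oxidises a caesium carboxylate of 7, CO2 is lost and a planar α-oxy radical forms at C2, while zerovalent nickel carrying the bipyridine inserts into the C–Br bond of 16, the resulting aryl bromide complex of divalent nickel traps the radical, reductive elimination from trivalent nickel makes the C2–aryl bond, the reduced divalent iridium complex returns monovalent nickel to zerovalent nickel, and the same cycle then removes the second carboxyl group of 17 or 18 and arylates C5. The closest known reaction type is the nickel and photoredox decarboxylative coupling of cyclic α-oxy acids (tetrahydrofuran-2-carboxylic and furanosyl acids) with aryl bromides, used here twice on one ring. No ring is closed, since the oxygen ring was made in step 1 and this step only joins three components at C2 and C5. Both new stereocentres are controlled by the cis methyl groups on C3 and C4: each planar radical is met by nickel, and receives its aryl group, on the ring face away from the adjacent methyl (the 1,2-trans preference known from furanosyl radicals), so the configuration of 7 at C2 and C5 plays no part and 17 and 18 converge on the single 2,3-trans, 3,4-cis, 4,5-trans product. The step needs diastereoselectivity at both radical centres, which the two methyl groups on one face secure, full conversion of the second carboxylate, which the excess of 16 and base secures, and oxidation of the carboxylate in preference to the electron-rich arenes and benzylic positions, which the low oxidation potential of α-oxy carboxylates and the silyl ethers secure.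

Step 11
Reactants: 19 bis(tert-butyldimethylsilyl) ether of the target
Product: 20 target CNP0116650.10
Conditions: Bu4NF, THF, 0 °C to rt; then H2O
Reagents that add atoms: none
Why: Fluoride-mediated desilylation of both silyl ethers, driven by the strength of the Si–F bond, runs under non-acidic conditions, so neither the benzylic ether carbons of the tetrahydrofuran nor the benzylic carbinols ionise and no stereocentre is affected.

**Compound list**

1 | diethyl 2,2'-oxydiacetate | CCOC(=O)COCC(=O)OCC | starting material
2 | butane-2,3-dione | CC(=O)C(C)=O | starting material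
3 | 5-(ethoxycarbonyl)-3,4-dimethylfuran-2-carboxylic acid (furan half ester, present as its potassium salt) | CCOC(=O)c1oc(C(=O)O)c(C)c1C | intermediate (not isolated)
4 | 3,4-dimethylfuran-2,5-dicarboxylic acid | OC(=O)c1oc(C(=O)O)c(C)c1C | intermediate
5 | dimethyl 3,4-dimethylfuran-2,5-dicarboxylate | COC(=O)c1oc(C(=O)OC)c(C)c1C | intermediate
6 | dimethyl (2R,3S,4R,5S)-3,4-dimethyltetrahydrofuran-2,5-dicarboxylate (all four substituents cis, meso) | COC(=O)[C@H]1O[C@@H](C(=O)OC)[C@@H](C)[C@H]1C | intermediate
7 | (2R,3S,4R,5S)-3,4-dimethyltetrahydrofuran-2,5-dicarboxylic acid (all four substituents cis, meso) | OC(=O)[C@H]1O[C@@H](C(=O)O)[C@@H](C)[C@H]1C | intermediate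
8 | 4-bromo-2-methoxyphenol | COc1cc(Br)ccc1O | starting material
9 | methyl (R)-lactate | C[C@@H](O)C(=O)OC | starting material
10 | methyl (S)-2-(4-bromo-2-methoxyphenoxy)propanoate | COC(=O)[C@H](C)Oc1ccc(Br)cc1OC | intermediate
11 | (S)-2-(4-bromo-2-methoxyphenoxy)-N-methoxy-N-methylpropanamide | CON(C)C(=O)[C@H](C)Oc1ccc(Br)cc1OC | intermediate
12 | 4-bromo-1,2-dimethoxybenzene | COc1ccc(Br)cc1OC | starting material
13 | (3,4-dimethoxyphenyl)magnesium bromide | COc1ccc([Mg]Br)cc1OC | intermediate (not isolated)
14 | (S)-2-(4-bromo-2-methoxyphenoxy)-1-(3,4-dimethoxyphenyl)propan-1-one | COc1ccc(C(=O)[C@H](C)Oc2ccc(Br)cc2OC)cc1OC | intermediate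
15 | (1R,2S)-2-(4-bromo-2-methoxyphenoxy)-1-(3,4-dimethoxyphenyl)propan-1-ol (erythro) | COc1ccc([C@@H](O)[C@H](C)Oc2ccc(Br)cc2OC)cc1OC | intermediate
16 | {[(1R,2S)-2-(4-bromo-2-methoxyphenoxy)-1-(3,4-dimethoxyphenyl)propyl]oxy}(tert-butyl)dimethylsilane | COc1ccc([C@@H](O[Si](C)(C)C(C)(C)C)[C@H](C)Oc2ccc(Br)cc2OC)cc1OC | intermediate
17 | (2S,3R,4S,5S)-5-[4-({(1R,2S)-1-[(tert-butyldimethylsilyl)oxy]-1-(3,4-dimethoxyphenyl)propan-2-yl}oxy)-3-methoxyphenyl]-3,4-dimethyltetrahydrofuran-2-carboxylic acid (aryl trans to the cis methyls, carboxyl cis to them) | COc1ccc([C@@H](O[Si](C)(C)C(C)(C)C)[C@H](C)Oc2ccc([C@H]3O[C@H](C(=O)O)[C@H](C)[C@@H]3C)cc2OC)cc1OC | intermediate (not isolated)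
18 | (2R,3S,4R,5R) ring diastereomer of 17 (same side chain, mirror-image ring, formed when the other carboxyl group of 7 reacts first) | COc1ccc([C@@H](O[Si](C)(C)C(C)(C)C)[C@H](C)Oc2ccc([C@@H]3O[C@@H](C(=O)O)[C@@H](C)[C@H]3C)cc2OC)cc1OC | intermediate (not isolated)
19 | (2R,3R,4S,5S)-2,5-bis[4-({(1R,2S)-1-[(tert-butyldimethylsilyl)oxy]-1-(3,4-dimethoxyphenyl)propan-2-yl}oxy)-3-methoxyphenyl]-3,4-dimethyltetrahydrofuran (2,3-trans, 3,4-cis, 4,5-trans) | COc1ccc([C@@H](O[Si](C)(C)C(C)(C)C)[C@H](C)Oc2ccc([C@H]3O[C@@H](c4ccc(O[C@@H](C)[C@H](O[Si](C)(C)C(C)(C)C)c5ccc(OC)c(OC)c5)c(OC)c4)[C@H](C)[C@@H]3C)cc2OC)cc1OC | intermediate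
20 | target CNP0116650.10: (1R,2S,1'R,2'S)-2,2'-{[(2R,3R,4S,5S)-3,4-dimethyltetrahydrofuran-2,5-diyl]bis[(2-methoxy-4,1-phenylene)oxy]}bis[1-(3,4-dimethoxyphenyl)propan-1-ol] | COc1ccc([C@@H](O)[C@H](C)Oc2ccc([C@H]3O[C@@H](c4ccc(O[C@@H](C)[C@H](O)c5ccc(OC)c(OC)c5)c(OC)c4)[C@H](C)[C@@H]3C)cc2OC)cc1OC | target

**Step count**

Total: 11 steps. Longest linear sequence: 7 steps (steps 5 to 11, from 8 and 9). The ring branch contributes 6 steps (steps 1 to 4, then 10 and 11).

**Steps most likely to fail**

Step 10. The second decarboxylative coupling may lag behind the first, because oxidative addition of the electron-rich bromide is slow; the second α-oxy radical would then be lost to hydrogen abstraction, or the reaction would stall at the monoaryl acids. Facial selection at the second radical may also be incomplete, since there the adjacent methyl and the aryl group already on the ring lie on opposite faces. The fallback sets out from 7 and 16 and returns at 19. It forms the same two bonds but generates the radical by reductive fragmentation of a redox-active ester and takes the aryl partner as an organozinc. Diacid 7 is esterified with N-hydroxyphthalimide (N,N'-diisopropylcarbodiimide, cat. 4-(dimethylamino)pyridine, CH2Cl2) to the bis(1,3-dioxoisoindolin-2-yl) diester F1. Bromide 16 is converted by bromine–lithium exchange (n-BuLi, THF, −78 °C) into the aryllithium F2 and then with ZnCl2 into the arylzinc chloride F3. Nickel-catalysed decarboxylative Negishi-type coupling of F1 with F3 (NiCl2(dme), 4,4'-di-tert-butyl-2,2'-bipyridine, THF/DMF, rt) should then give 19. The same ring radicals are involved, so the same preference for aryl delivery anti to the adjacent methyl is expected; the fallback addresses reactivity, not facial selectivity.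

Step 1. Base-induced self-condensation of the enolisable diketone 2 may outrun the crossed double aldol condensation, so that little furan forms. The fallback sets out from 1 and returns at 4. It closes the ring on a non-enolisable 1,2-dielectrophile and adds the methyl groups afterwards. Double Claisen-type condensation of 1 with diethyl oxalate (NaOEt, EtOH, reflux; then HCl) gives diethyl 3,4-dihydroxyfuran-2,5-dicarboxylate F4. Tf2O and pyridine in CH2Cl2 at 0 °C convert it into diethyl 3,4-bis(trifluoromethylsulfonyloxy)furan-2,5-dicarboxylate F5. Twofold Suzuki–Miyaura methylation (trimethylboroxine, Pd(dppf)Cl2, K2CO3, dioxane, 90 °C) gives diethyl 3,4-dimethylfuran-2,5-dicarboxylate F6, and saponification (NaOH, EtOH/H2O; then HCl) gives 4.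

Step 8. Zinc chelation by the weakly basic aryl ether oxygen may be incomplete, so that the open-chain (Felkin–Anh) pathway competes and hydride delivery shows poor facial selectivity. The fallback sets out from 14 and returns at 15. It sets the carbinol configuration by a stereospecific inversion instead of by the reduction. Ketone 14 is reduced with NaBH4 in MeOH, and 15 is separated by chromatography from its carbinol epimer, the threo alcohol (1S,2S)-2-(4-bromo-2-methoxyphenoxy)-1-(3,4-dimethoxyphenyl)propan-1-ol F7. Mitsunobu esterification of F7 with 4-nitrobenzoic acid (PPh3, diisopropyl azodicarboxylate, THF, 0 °C) inverts the carbinol carbon and gives the (1R,2S) 4-nitrobenzoate F8. Methanolysis (K2CO3 cat., MeOH) then gives 15, so both epimers from the reduction end up as 15.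

**Further compounds**

F1 | step 10 | bis(1,3-dioxoisoindolin-2-yl) (2R,3S,4R,5S)-3,4-dimethyltetrahydrofuran-2,5-dicarboxylate | O=C(ON1C(=O)c2ccccc2C1=O)[C@H]1O[C@@H](C(=O)ON2C(=O)c3ccccc3C2=O)[C@@H](C)[C@H]1C
F2 | step 10 | aryllithium from 16: {4-[((1R,2S)-1-[(tert-butyldimethylsilyl)oxy]-1-(3,4-dimethoxyphenyl)propan-2-yl)oxy]-3-methoxyphenyl}lithium | COc1ccc([C@@H](O[Si](C)(C)C(C)(C)C)[C@H](C)Oc2ccc([Li])cc2OC)cc1OC
F3 | step 10 | arylzinc chloride from 16: {4-[((1R,2S)-1-[(tert-butyldimethylsilyl)oxy]-1-(3,4-dimethoxyphenyl)propan-2-yl)oxy]-3-methoxyphenyl}zinc chloride | COc1ccc([C@@H](O[Si](C)(C)C(C)(C)C)[C@H](C)Oc2ccc([Zn]Cl)cc2OC)cc1OC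
F4 | step 1 | diethyl 3,4-dihydroxyfuran-2,5-dicarboxylate | CCOC(=O)c1oc(C(=O)OCC)c(O)c1O
F5 | step 1 | diethyl 3,4-bis(trifluoromethylsulfonyloxy)furan-2,5-dicarboxylate | CCOC(=O)c1oc(C(=O)OCC)c(OS(=O)(=O)C(F)(F)F)c1OS(=O)(=O)C(F)(F)F
F6 | step 1 | diethyl 3,4-dimethylfuran-2,5-dicarboxylate | CCOC(=O)c1oc(C(=O)OCC)c(C)c1C
F7 | step 8 | (1S,2S)-2-(4-bromo-2-methoxyphenoxy)-1-(3,4-dimethoxyphenyl)propan-1-ol (threo) | COc1ccc([C@H](O)[C@H](C)Oc2ccc(Br)cc2OC)cc1OC
F8 | step 8 | (1R,2S)-2-(4-bromo-2-methoxyphenoxy)-1-(3,4-dimethoxyphenyl)propyl 4-nitrobenzoate | COc1ccc([C@@H](OC(=O)c3ccc(cc3)[N+](=O)[O-])[C@H](C)Oc2ccc(Br)cc2OC)cc1OC
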